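## The problem

The target 15, 5,7-dihydroxy-3-(4-hydroxy-2-methoxyphenyl)-6,8-bis(3-methylbut-2-enyl)chromen-4-one, is an isoflavone: a benzo-fused 4-pyranone (rings A and C) with aryl ring B on C3. It has no stereocentre, so the task is one of regiochemistry and functional-group tolerance. The one carbinol centre that appears on the way is erased by oxidation. Ring A is hexasubstituted (OH at C5 and C7, prenyl at C6 and C8, the carbonyl on C4a, the ring oxygen on C8a), so the C4 carbon has to be attached between two ortho oxygens. The prenyl groups are the fragile part: under acid their olefins add a neighbouring phenol to give 2,2-dimethylchromans, they react with electrophilic halogen, and they are competent partners in olefin metathesis. Ring B must keep its 2'-methyl ether while three phenols (5-OH, 7-OH, 4'-OH) are set free, which calls for a protecting group removable without touching an aryl methyl ether or a prenyl olefin. The feature that guides the plan is that ring C holds exactly one olefin, C2=C3, between O1 and the aryl-bearing C3. Cutting it leaves a vinyl ether on O1 and a 1,1-disubstituted α-aryl enone at C3/C4, two terminal olefins held ortho on ring A that a ruthenium alkylidene can join.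

## Retrosynthesis

**Phenol unmasking.** The three O–CH2 acetal bonds of tris(methoxymethyl) ether 14 are cut last. One acetal type on all three phenols allows a single deprotection, and the 2'-methyl ether is inert to it. The forward step must cleave three acetals without adding a phenol or chloride to a prenyl olefin.

**C6–C1'' and C8–C1''.** Both prenyl groups of 14 are cut back to the bromines of dibromochromenone 12 and two equivalents of stannane 13. Carrying prenyl groups from the start would expose them to bromination and put a third and fourth olefin into the metathesis substrate. An 8-prenyl group in particular could close a six-membered ring onto the O-vinyl group. Bromine is inert to ruthenium and marks both positions. The forward step is a twofold cross-coupling at two flanked bromides that must deliver the linear prenyl isomer.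

**C2=C3 (ring C).** Chromenone 12 is opened across its only olefin to enone 11, which carries an O-vinyl group on the future O1 and a methylene on the future C3. The neighbouring cuts (O1–C2 by addition–elimination, C3–C1' by coupling to a 3-halochromone) are the classical ones. This cut is taken because both ring carbons arrive as plain terminal olefins at the final oxidation level, and the closure is neutral and loses only ethene. The precursor has one ring fewer and no new functional-group demands. The forward step asks a ruthenium carbene formed on an enol ether to close onto a hindered, electron-poor 1,1-disubstituted olefin, and this is the untested part.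

**C3–C4 and the ketone oxidation level.** Enone 11 comes from allylic alcohol 10 by oxidation. Alcohol 10 is cut between the carbinol carbon and the vinyl carbon into aldehyde 4 and the 1-arylvinyl nucleophile 9, made through vinyllithium 8 from sulfonylhydrazone 7. Addition to an aldehyde is preferred over acylation because the carbonyl sits between two ortho substituents. The Shapiro route is preferred over methylenation of a deoxybenzoin because it gives the 1,1-disubstituted olefin directly from a methyl ketone. The forward sequence must tolerate two aryl bromides next to a carbanion.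

**Ring A fragment.** Aldehyde 4 is cut at the O–vinyl bond to phenol 3, at the two C–Br bonds to 2, and at two O–CH2 bonds to aldehyde 1. In 1 the hydroxyl that stays hydrogen-bonded to the formyl group is left free by bis-protection, and it is exactly the future O1. Bromination must come before vinylation, since a vinyl ether would not survive an electrophilic bromine source.

**Ring B fragment.** Hydrazone 7 is cut at C=N to ketone 6, and 6 at its acetal to acetophenone 5, which already carries the 2-methoxy and 4-hydroxy pattern of ring B.

## Roads not taken

**Alternative 1: double aromatic Claisen rearrangement.** The cut is at the two aryl–prenyl bonds, traced to O-bound 1,1-dimethylallyl groups.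
- Key step: on gentle warming, each tertiary allyl ether of 3,5-bis(2-methylbut-3-en-2-yloxy)phenol A1 should migrate by a [3,3] shift to a neighbouring ring carbon with inversion of the allyl unit. Tautomerisation then gives 2,4-bis(3-methylbut-2-enyl)benzene-1,3,5-triol A2.
- Merits: no halogen, tin or palladium is needed and the prenyl groups arrive in their normal form. Any pair of different ortho carbons gives the same A2, and A2 is symmetric, so later acylation and ring closure have no regiochemical choice.
- Weak points: the two ethers of A1 share one ortho carbon, and migration of both to it gives a blocked dienone. A1 itself needs a selective double etherification with a tertiary allyl group. Carrying A2 forward means acid-mediated C-acylation at its last, hindered ring carbon to the deoxybenzoin 2-(4-hydroxy-2-methoxyphenyl)-1-[2,4,6-trihydroxy-3,5-bis(3-methylbut-2-enyl)phenyl]ethanone A3. Those are the conditions under which a prenyl group cyclises onto an ortho hydroxyl. A3 would then still need a one-carbon unit for C2 and closure of ring C.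
- Comparison: this road is clearly shorter and avoids stoichiometric tin. The chosen plan sets against it that the prenyl groups meet no electrophile and only one mild acid treatment, and that every ring A substituent is placed by a formyl group or a halogen.

**Alternative 2: Danheiser benzannulation of ring A.** The cut removes three C–C bonds of ring A (C6–C7, C7–C8, C4a–C8a).
- Key step: heating 3-ethoxy-4-(3-methylbut-2-enyl)cyclobut-2-en-1-one A4 with [(5-methylhex-4-en-1-yn-1-yl)oxy]tri(propan-2-yl)silane A5 opens A4 to a vinylketene (4π), which adds the siloxyalkyne in a [2+2] step. A second 4π opening, 6π closure and tautomerisation follow. The product is 3-ethoxy-2,6-bis(3-methylbut-2-enyl)-5-[tri(propan-2-yl)silyloxy]phenol A6.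
- Merits: one metal-free step fixes both prenyl groups and three differentiated oxygens with full regiocontrol, and A6 keeps a single ring CH as the future C4a.
- Weak points: it builds a benzene ring that a commercial triphenol already supplies. A4 and A5 each need several steps, and the ketene intermediates carry prenyl olefins that can be trapped. The ethyl ether of A6 ends on O5 and would have to be cleaved next to two prenyl groups and the 2'-methyl ether. Acylation of A6 at C4a and the whole of ring C are still to be made.
- Comparison: it is superior in differentiating the ring A oxygens, but the target does not need that, since O5 and O7 both end as free hydroxyls. It is inferior in step count and in the dealkylation; the chosen plan avoids both with a symmetric protecting scheme.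

**Alternative 3: carbonylative Stille coupling around C4.** The cut is at C4–C4a and C3–C4, with the carbonyl carbon supplied from the gas phase.
- Key step: with Pd(PPh3)4 under carbon monoxide, zerovalent palladium adds oxidatively to 2-iodo-1,3,5-tris(methoxymethoxy)-4,6-bis(3-methylbut-2-enyl)benzene A7 and carbon monoxide inserts. The resulting aroylpalladium then takes the vinyl group of tributyl{(E)-2-methoxy-1-[2-methoxy-4-(methoxymethoxy)phenyl]ethenyl}stannane A8. This gives (E)-3-methoxy-2-[2-methoxy-4-(methoxymethoxy)phenyl]-1-[2,4,6-tris(methoxymethoxy)-3,5-bis(3-methylbut-2-enyl)phenyl]prop-2-en-1-one A9. Acid would then remove the acetals of A9 and close ring C by addition–elimination.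
- Merits: it is the most convergent road. In A9 the C2 carbon arrives at the right oxidation level, and the ring closure is of a long-established type and could coincide with deprotection.
- Weak points: oxidative addition into the hexasubstituted, electron-rich iodide A7, flanked by two acetal oxygens, is slow. Transmetalation from the α-aryl stannane A8 is hindered, and direct coupling and protodestannylation compete. A8 is not trivially made with defined geometry. A7 needs iodine and two prenyl groups on one ring, and prenyl olefins do not tolerate electrophilic iodination.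
- Comparison: if A7 and A8 were in hand, this endgame through A9 would be shorter than the chosen one and rest on a known closure; in that respect it is better. The chosen plan sets against it fragments made in three or four standard steps, prenyl groups absent during halogenation, and an unprecedented step that has a known-chemistry bypass from the same precursor.

Key step: step 8

Assumption: hydrazone 7 is drawn as the E isomer expected to predominate; either isomer gives the same vinyl anion because only the methyl group carries α-hydrogens. Alcohol 10 is racemic and its stereocentre is removed in step 7.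

## Route

Step 1
Reactants: 1 2,4,6-trihydroxybenzaldehyde
Product: 2 2-hydroxy-4,6-bis(methoxymethoxy)benzaldehyde
Conditions: MOMCl (2.2 equiv), i-Pr2NEt, CH2Cl2, 0 °C to rt
Reagents that add atoms: chloromethyl methyl ether, COCCl
Why: O-alkylation (MOM protection); once one ortho hydroxyl is etherified the other is locked in a hydrogen bond to the formyl oxygen and is left free, which is the hydroxyl needed later as O1.

Step 2
Reactants: 2 2-hydroxy-4,6-bis(methoxymethoxy)benzaldehyde
Product: 3 3,5-dibromo-2-hydroxy-4,6-bis(methoxymethoxy)benzaldehyde
Conditions: NBS (2.1 equiv), DMF, 0 °C to rt, dark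
Reagents that add atoms: N-bromosuccinimide, O=C1CCC(=O)N1Br
Why: Electrophilic aromatic bromination; C3 and C5 are the only open positions and each is ortho or para to three oxygen donors, and NBS in DMF releases no HBr, so the acetals should survive.

Step 3
Reactants: 3 3,5-dibromo-2-hydroxy-4,6-bis(methoxymethoxy)benzaldehyde
Product: 4 3,5-dibromo-2-(ethenyloxy)-4,6-bis(methoxymethoxy)benzaldehyde
Conditions: 2,4,6-trivinylcyclotriboroxane–pyridine complex, Cu(OAc)2, pyridine, CH2Cl2, air, rt
Reagents that add atoms: 2,4,6-trivinylcyclotriboroxane–pyridine complex, C=CB1OB(C=C)OB(C=C)O1.c1ccncc1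
Why: Chan–Lam-type oxidative O-vinylation: the vinyl group passes from boron to the copper phenoxide, air oxidises copper to the trivalent state and C–O reductive elimination follows; at room temperature the aryl bromides, aldehyde and acetals should be untouched.

Step 4
Reactants: 5 1-(4-hydroxy-2-methoxyphenyl)ethanone
Product: 6 1-[2-methoxy-4-(methoxymethoxy)phenyl]ethanone
Conditions: MOMCl, i-Pr2NEt, CH2Cl2, 0 °C to rt
Reagents that add atoms: chloromethyl methyl ether, COCCl
Why: O-alkylation (MOM protection) of the only phenol, giving ring B the same acetal as ring A so one deprotection serves at the end.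

Step 5
Reactants: 6 1-[2-methoxy-4-(methoxymethoxy)phenyl]ethanone
Product: 7 N'-[(1E)-1-[2-methoxy-4-(methoxymethoxy)phenyl]ethylidene]-2,4,6-tri(propan-2-yl)benzenesulfonohydrazide
Conditions: 2,4,6-tri(propan-2-yl)benzenesulfonohydrazide, THF, cat. AcOH, rt
Reagents that add atoms: 2,4,6-tri(propan-2-yl)benzenesulfonohydrazide, CC(C)c1cc(C(C)C)c(S(=O)(=O)NN)c(C(C)C)c1
Why: Condensation of a ketone with a sulfonylhydrazide; the trisyl group is chosen because it has no ortho hydrogens to be metalated and its dianion fragments at 0 °C.

Step 6
Reactants: 7 N'-[(1E)-1-[2-methoxy-4-(methoxymethoxy)phenyl]ethylidene]-2,4,6-tri(propan-2-yl)benzenesulfonohydrazide, 4 3,5-dibromo-2-(ethenyloxy)-4,6-bis(methoxymethoxy)benzaldehyde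
Product: 10 1-[3,5-dibromo-2-(ethenyloxy)-4,6-bis(methoxymethoxy)phenyl]-2-[2-methoxy-4-(methoxymethoxy)phenyl]prop-2-en-1-ol (racemic), via 1-arylvinyllithium 8 (not isolated), via 1-arylvinylmagnesium bromide 9 (not isolated)
Conditions: n-BuLi (2.0 equiv per 7), THF, −78 to 0 °C; MgBr2·OEt2, −78 °C; then 4, −78 to −20 °C; H2O
Reagents that add atoms: none
Why: Shapiro reaction: N–H and methyl deprotonation give a dianion that loses sulfinate and N2 to form vinyllithium 8; transmetalation to the magnesium reagent 9 removes the risk of bromine–lithium exchange on 4, and 1,2-addition to the aldehyde gives 10, whose carbinol centre forms without control and is erased in step 7.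

Step 7
Reactants: 10 1-[3,5-dibromo-2-(ethenyloxy)-4,6-bis(methoxymethoxy)phenyl]-2-[2-methoxy-4-(methoxymethoxy)phenyl]prop-2-en-1-ol (racemic)
Product: 11 1-[3,5-dibromo-2-(ethenyloxy)-4,6-bis(methoxymethoxy)phenyl]-2-[2-methoxy-4-(methoxymethoxy)phenyl]prop-2-en-1-one
Conditions: Dess–Martin periodinane, pyridine, CH2Cl2, 0 °C to rt
Reagents that add atoms: none
Why: Dess–Martin oxidation of a hindered benzylic, allylic secondary alcohol; pyridine buffers the acetic acid so the vinyl ether and acetals should survive, and the α-aryl enone is taken on without storage.

Step 8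
Reactants: 11 1-[3,5-dibromo-2-(ethenyloxy)-4,6-bis(methoxymethoxy)phenyl]-2-[2-methoxy-4-(methoxymethoxy)phenyl]prop-2-en-1-one
Product: 12 6,8-dibromo-5,7-bis(methoxymethoxy)-3-[2-methoxy-4-(methoxymethoxy)phenyl]chromen-4-one
Conditions: second-generation Hoveyda–Grubbs catalyst (10 mol %, two portions), toluene (0.003 M), 90 °C, argon sparge
Reagents that add atoms: none
Why: Proposed new method: the catalyst benzylidene should exchange with the unhindered O-vinyl group of 11 to give an aryloxymethylidene [Ru]=CH–OAr, whose donor stabilisation is reduced by the acyl and bromo substituents on ring A, so it should stay more reactive than the alkoxycarbenes that arrest metathesis. This carbene adds to the ortho-tethered 1,1-disubstituted enone olefin in a [2+2] step with ruthenium on the terminal CH2, and cycloreversion of the ruthenacyclobutane releases 12 and [Ru]=CH2, which takes up the next vinyl ether with loss of ethene. The closest known reaction type is ring-closing metathesis of aryl vinyl ethers bearing an ortho allyl or propenyl group to 4H-chromenes and benzofurans, together with closures onto acrylate-type olefins; what is new is that the catalyst must load on the enol ether and close onto an α-aryl enone. Ring C closes as a six-membered ring between two olefins held ortho on ring A, C2=C3 is the only bond formed and no stereocentre is created. The step needs ring closure to win over oligomerisation and over decay of the resting aryloxycarbene; the ortho geometry, high dilution, removal of ethene by sparging and the absence of any third olefin (bromine stands at C6 and C8 in place of prenyl) should secure this. The product olefin is trisubstituted and part of a conjugated 4-pyranone, so the closure should not be reversed.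

Step 9
Reactants: 12 6,8-dibromo-5,7-bis(methoxymethoxy)-3-[2-methoxy-4-(methoxymethoxy)phenyl]chromen-4-one, 13 tributyl(3-methylbut-2-enyl)stannane
Product: 14 5,7-bis(methoxymethoxy)-3-[2-methoxy-4-(methoxymethoxy)phenyl]-6,8-bis(3-methylbut-2-enyl)chromen-4-one
Conditions: 13 (3 equiv), Pd(PPh3)4 (10 mol %), CsF, DMF, 100 °C
Reagents that add atoms: none
Why: Twofold Stille coupling: zerovalent palladium inserts into each C–Br bond, fluoride-activated prenyl transfer from tin follows, and reductive elimination at the less hindered primary terminus of the prenylpalladium should give the linear prenyl groups; the chromenone and acetals are inert to these neutral conditions.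

Step 10
Reactants: 14 5,7-bis(methoxymethoxy)-3-[2-methoxy-4-(methoxymethoxy)phenyl]-6,8-bis(3-methylbut-2-enyl)chromen-4-one
Product: 15 5,7-dihydroxy-3-(4-hydroxy-2-methoxyphenyl)-6,8-bis(3-methylbut-2-enyl)chromen-4-one
Conditions: HCl (3 M aq), MeOH, 45 °C
Reagents that add atoms: none
Why: Acid-catalysed acetal cleavage (MOM removal) with methanol trapping the oxocarbenium ion; the aryl methyl ether is stable, and dilute acid at moderate temperature is chosen to keep the prenyl olefins from adding the freed ortho phenols.

## Compound list

1 | 2,4,6-trihydroxybenzaldehyde | O=Cc1c(O)cc(O)cc1O | starting material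
2 | 2-hydroxy-4,6-bis(methoxymethoxy)benzaldehyde | COCOc1cc(O)c(C=O)c(OCOC)c1 | intermediate
3 | 3,5-dibromo-2-hydroxy-4,6-bis(methoxymethoxy)benzaldehyde | COCOc1c(Br)c(O)c(C=O)c(OCOC)c1Br | intermediate
4 | 3,5-dibromo-2-(ethenyloxy)-4,6-bis(methoxymethoxy)benzaldehyde | C=COc1c(Br)c(OCOC)c(Br)c(OCOC)c1C=O | intermediate
5 | 1-(4-hydroxy-2-methoxyphenyl)ethanone | CC(=O)c1ccc(O)cc1OC | starting material
6 | 1-[2-methoxy-4-(methoxymethoxy)phenyl]ethanone | CC(=O)c1ccc(OCOC)cc1OC | intermediate
7 | N'-[(1E)-1-[2-methoxy-4-(methoxymethoxy)phenyl]ethylidene]-2,4,6-tri(propan-2-yl)benzenesulfonohydrazide | C/C(=N\NS(=O)(=O)c1c(C(C)C)cc(C(C)C)cc1C(C)C)c1ccc(OCOC)cc1OC | intermediate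
8 | {1-[2-methoxy-4-(methoxymethoxy)phenyl]ethenyl}lithium | [Li]C(=C)c1ccc(OCOC)cc1OC | intermediate (not isolated)
9 | bromo{1-[2-methoxy-4-(methoxymethoxy)phenyl]ethenyl}magnesium | Br[Mg]C(=C)c1ccc(OCOC)cc1OC | intermediate (not isolated)
10 | 1-[3,5-dibromo-2-(ethenyloxy)-4,6-bis(methoxymethoxy)phenyl]-2-[2-methoxy-4-(methoxymethoxy)phenyl]prop-2-en-1-ol (racemic) | C=COc1c(Br)c(OCOC)c(Br)c(OCOC)c1C(O)C(=C)c1ccc(OCOC)cc1OC | intermediate
11 | 1-[3,5-dibromo-2-(ethenyloxy)-4,6-bis(methoxymethoxy)phenyl]-2-[2-methoxy-4-(methoxymethoxy)phenyl]prop-2-en-1-one | C=COc1c(Br)c(OCOC)c(Br)c(OCOC)c1C(=O)C(=C)c1ccc(OCOC)cc1OC | intermediate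
12 | 6,8-dibromo-5,7-bis(methoxymethoxy)-3-[2-methoxy-4-(methoxymethoxy)phenyl]chromen-4-one | COCOc1ccc(-c2coc3c(Br)c(OCOC)c(Br)c(OCOC)c3c2=O)c(OC)c1 | intermediate
13 | tributyl(3-methylbut-2-enyl)stannane | CC(C)=CC[Sn](CCCC)(CCCC)CCCC | starting material
14 | 5,7-bis(methoxymethoxy)-3-[2-methoxy-4-(methoxymethoxy)phenyl]-6,8-bis(3-methylbut-2-enyl)chromen-4-one | COCOc1ccc(-c2coc3c(CC=C(C)C)c(OCOC)c(CC=C(C)C)c(OCOC)c3c2=O)c(OC)c1 | intermediate
15 | 5,7-dihydroxy-3-(4-hydroxy-2-methoxyphenyl)-6,8-bis(3-methylbut-2-enyl)chromen-4-one | COc1cc(O)ccc1-c1coc2c(CC=C(C)C)c(O)c(CC=C(C)C)c(O)c2c1=O | target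

## Step count and risks

Total: 10 steps. Longest linear sequence: 8 steps (steps 1, 2, 3, 6, 7, 8, 9, 10); the ring B branch (steps 4 and 5) joins at step 6.

**Step 8 (key step, proposed new method).** The likeliest failure is arrest of the catalyst as the aryloxycarbene, which may not engage the hindered, electron-poor 1,1-disubstituted olefin and decays thermally to inactive ruthenium hydride species. Intermolecular metathesis to oligomers is the second risk. The fallback uses known chemistry and sets out from 11. The vinyl ether is cleaved under neutral conditions (HgCl2, HgO, aqueous acetone, rt) to 1-[3,5-dibromo-2-hydroxy-4,6-bis(methoxymethoxy)phenyl]-2-[2-methoxy-4-(methoxymethoxy)phenyl]prop-2-en-1-one F1. With Et3N its phenol adds to the enone in a 6-endo oxa-Michael closure, giving racemic 6,8-dibromo-5,7-bis(methoxymethoxy)-3-[2-methoxy-4-(methoxymethoxy)phenyl]-2,3-dihydrochromen-4-one F2. Dehydrogenation with DDQ in 1,4-dioxane at reflux returns to the route at 12.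

**Step 3.** Vinyl transfer and C–O reductive elimination may be slow at a phenol flanked by bromine and a formyl group, which can also hold copper as a salicylaldehyde-type chelate. Fallback from 3: O-alkylation with 1,2-dibromoethane (K2CO3, DMF, 60 °C) to 3,5-dibromo-2-(2-bromoethoxy)-4,6-bis(methoxymethoxy)benzaldehyde F3, then E2 elimination with KOt-Bu in THF at 0 °C, returning at 4.

**Step 6.** Metalation of ring B between its methoxy and acetal oxygens may compete with hydrazone α-deprotonation. Residual organolithium may exchange with a ring A bromine, and addition to the doubly ortho-substituted aldehyde may be slow. Fallback from 6: enol triflation (KN(SiMe3)2, PhNTf2, THF, −78 °C) to 1-[2-methoxy-4-(methoxymethoxy)phenyl]ethenyl trifluoromethanesulfonate F4, then Nozaki–Hiyama–Kishi coupling with 4 (CrCl2, cat. NiCl2, DMF, rt), returning at 10. Zerovalent nickel should insert into the vinyl triflate well before the hindered aryl bromides, and the organochromium adds only to the aldehyde.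

**Step 9.** The second coupling at a flanked bromide may stall, protodebromination may intervene, and allylic transposition may give 1,1-dimethylallyl isomers. Fallback from 12: twofold Stille coupling with allyltributylstannane (Pd(PPh3)4, CsF, DMF, 100 °C), which has no regiochemical ambiguity, to 5,7-bis(methoxymethoxy)-3-[2-methoxy-4-(methoxymethoxy)phenyl]-6,8-bis(prop-2-enyl)chromen-4-one F5. Cross-metathesis with 2-methylbut-2-ene (second-generation Grubbs catalyst, CH2Cl2, 40 °C) then returns at 14; the trisubstituted C2=C3 olefin is not expected to take part.

**Step 10.** Acid may promote addition of the freed 5- or 7-hydroxyl to an adjacent prenyl olefin (chroman formation) or hydrochlorination of the olefins. Fallback from 12, reversing the order of the last two operations: the acetals are removed first (HCl, MeOH, 45 °C), when no acid-sensitive group is present, to give 6,8-dibromo-5,7-dihydroxy-3-(4-hydroxy-2-methoxyphenyl)chromen-4-one F6. Base-free twofold Stille coupling with 13 (Pd(PPh3)4, DMF, 100 °C) then returns at 15, so the prenyl groups never meet acid.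

## Further compounds

F1 | step 8 | 1-[3,5-dibromo-2-hydroxy-4,6-bis(methoxymethoxy)phenyl]-2-[2-methoxy-4-(methoxymethoxy)phenyl]prop-2-en-1-one | C=C(C(=O)c1c(O)c(Br)c(OCOC)c(Br)c1OCOC)c1ccc(OCOC)cc1OC
F2 | step 8 | 6,8-dibromo-5,7-bis(methoxymethoxy)-3-[2-methoxy-4-(methoxymethoxy)phenyl]-2,3-dihydrochromen-4-one (racemic) | COCOc1ccc(C2COc3c(Br)c(OCOC)c(Br)c(OCOC)c3C2=O)c(OC)c1
F3 | step 3 | 3,5-dibromo-2-(2-bromoethoxy)-4,6-bis(methoxymethoxy)benzaldehyde | O=Cc1c(OCCBr)c(Br)c(OCOC)c(Br)c1OCOC
F4 | step 6 | 1-[2-methoxy-4-(methoxymethoxy)phenyl]ethenyl trifluoromethanesulfonate | C=C(OS(=O)(=O)C(F)(F)F)c1ccc(OCOC)cc1OC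
F5 | step 9 | 5,7-bis(methoxymethoxy)-3-[2-methoxy-4-(methoxymethoxy)phenyl]-6,8-bis(prop-2-enyl)chromen-4-one | COCOc1ccc(-c2coc3c(CC=C)c(OCOC)c(CC=C)c(OCOC)c3c2=O)c(OC)c1
F6 | step 10 | 6,8-dibromo-5,7-dihydroxy-3-(4-hydroxy-2-methoxyphenyl)chromen-4-one | COc1cc(O)ccc1-c1coc2c(Br)c(O)c(Br)c(O)c2c1=O
A1 | alternative 1 | 3,5-bis(2-methylbut-3-en-2-yloxy)phenol | C=CC(C)(C)Oc1cc(O)cc(OC(C)(C)C=C)c1
A2 | alternative 1 | 2,4-bis(3-methylbut-2-enyl)benzene-1,3,5-triol | CC(C)=CCc1c(O)cc(O)c(CC=C(C)C)c1O
A3 | alternative 1 | 2-(4-hydroxy-2-methoxyphenyl)-1-[2,4,6-trihydroxy-3,5-bis(3-methylbut-2-enyl)phenyl]ethanone | COc1cc(O)ccc1CC(=O)c1c(O)c(CC=C(C)C)c(O)c(CC=C(C)C)c1O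
A4 | alternative 2 | 3-ethoxy-4-(3-methylbut-2-enyl)cyclobut-2-en-1-one | CCOC1=CC(=O)C1CC=C(C)C
A5 | alternative 2 | [(5-methylhex-4-en-1-yn-1-yl)oxy]tri(propan-2-yl)silane | CC(C)=CCC#CO[Si](C(C)C)(C(C)C)C(C)C
A6 | alternative 2 | 3-ethoxy-2,6-bis(3-methylbut-2-enyl)-5-[tri(propan-2-yl)silyloxy]phenol | CCOc1cc(O[Si](C(C)C)(C(C)C)C(C)C)c(CC=C(C)C)c(O)c1CC=C(C)C
A7 | alternative 3 | 2-iodo-1,3,5-tris(methoxymethoxy)-4,6-bis(3-methylbut-2-enyl)benzene | COCOc1c(I)c(OCOC)c(CC=C(C)C)c(OCOC)c1CC=C(C)C
A8 | alternative 3 | tributyl{(E)-2-methoxy-1-[2-methoxy-4-(methoxymethoxy)phenyl]ethenyl}stannane | CO/C=C(/[Sn](CCCC)(CCCC)CCCC)c1ccc(OCOC)cc1OC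
A9 | alternative 3 | (E)-3-methoxy-2-[2-methoxy-4-(methoxymethoxy)phenyl]-1-[2,4,6-tris(methoxymethoxy)-3,5-bis(3-methylbut-2-enyl)phenyl]prop-2-en-1-one | CO/C=C(/C(=O)c1c(OCOC)c(CC=C(C)C)c(OCOC)c(CC=C(C)C)c1OCOC)c1ccc(OCOC)cc1OC
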